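The route rests on cutting C8–C9 in ring B. The feature used is ring B's C7=C8 double bond carrying the C17 carboxyl, with the C6 oxygen on one side and, on the other, stereocentre C9 bearing the C11–C12 chain. This is what remains when the α-carbon of an enoate has been joined to the β-carbon of an enal. One phosphine-catalysed Rauhut–Currier cycloisomerisation forms C8–C9, closes ring B, sets C9 and leaves a C12 aldehyde for the diene. The precursor is an enantiopure ring-A cyclohexane with trans arms, an (E)-enal on quaternary C10 and an (E)-γ-silyloxy enoate on C5. C6 travels as the epimer that cyclises best and is corrected afterwards.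

Key step: step 11

Remarks on the chemistry
- Numbering and configuration: labdane numbering is used for every intermediate. The SMILES is read as 5R,6S,9S,10S,12E (ent-labdane series). This means a trans-decalin, C11 equatorial and cis to the axial C10 methyl, and the 6-acetoxy group axial on the face of the axial C4 and C10 methyls.
- C5: the two faces of an exocyclic C5=C6 alkene differ only in CH3 versus CH2R on C10, so an external borane cannot be trusted. The B–H bond is therefore delivered from the C10 arm itself (step 4).
- C6: additions to the C6 aldehyde are hard to predict. An axial 6-silyloxy group would also have to sit between C4 and C10 in the rotamer that closes the ring. The 6R (equatorial) epimer is therefore used for the ring closure, and C6 is fixed later on the rigid decalin (steps 15 and 16).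
- Assumption: (S)-t-BuPHOX, methyl (E)-3-iodoacrylate and 2-(triphenylphosphoranylidene)propanal are bought. If the enantiomeric purity reached in step 2 must be raised, the diol of step 4 is recrystallised.

Step 1
Reactants: 1 2,2,6-trimethylcyclohexan-1-one (racemic); 2 allyl chloroformate
Product: 4 allyl 2,6,6-trimethylcyclohex-1-en-1-yl carbonate, via lithium enolate 3 (not isolated)
Conditions: LiHMDS, THF, 0 °C; then 2, −78 °C
Reagents that add atoms: allyl chloroformate (2), C=CCOC(=O)Cl
Why: Enolate O-acylation: only one α-carbon of 1 carries hydrogen, so a single enolate forms, and the hard chloroformate traps it on oxygen to give the enol carbonate.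

Step 2
Reactants: 4 allyl 2,6,6-trimethylcyclohex-1-en-1-yl carbonate
Product: 5 (S)-2-allyl-2,6,6-trimethylcyclohexan-1-one
Conditions: Pd2(dba)3 (2.5 mol %), (S)-t-BuPHOX (6 mol %), THF, 25 °C
Reagents that add atoms: none
Why: Palladium-catalysed decarboxylative asymmetric allylic alkylation (Tsuji–Trost type): loss of CO2 releases the tetrasubstituted enolate, which is allylated at carbon inside the chiral PHOX pocket, the S ligand giving the S quaternary centre (C10) in the sense known for 2-alkylcyclohexanone enol carbonates.

Step 3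
Reactants: 5 (S)-2-allyl-2,6,6-trimethylcyclohexan-1-one; 6 methyltriphenylphosphonium bromide
Product: 7 (S)-1-allyl-1,3,3-trimethyl-2-methylidenecyclohexane
Conditions: 6 (3 equiv), KOtBu (3 equiv), toluene, reflux
Reagents that add atoms: methyltriphenylphosphonium bromide (6), C[P+](c1ccccc1)(c1ccccc1)c1ccccc1.[Br-]
Why: Wittig methylenation with potassium tert-butoxide in hot toluene is the standard recipe for hindered ketones, and since 5 has no α-hydrogen it can neither enolise nor lose the C10 configuration.

Step 4
Reactants: 7 (S)-1-allyl-1,3,3-trimethyl-2-methylidenecyclohexane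
Product: 10 3-[(1S,2R)-2-(hydroxymethyl)-1,3,3-trimethylcyclohexyl]propan-1-ol, via alkyl(thexyl)borane 8 (not isolated), via trans-fused B-thexylborepane 9 (not isolated)
Conditions: thexylborane (1.3 equiv, from BH3·THF + 2,3-dimethylbut-2-ene), THF, 0.02 M, slow addition of 7 at −20 °C, then 23–45 °C; NaOH, H2O2, 0 °C
Reagents that add atoms: hydrogen peroxide, OO
Why: Cyclic hydroboration of a 1,5-diene: boron first takes the open C11=C12 vinyl group (B on C12), and the remaining B–H bond, now tied to the C10 arm, adds syn to the hindered C5=C6 bond (B on C6, H on C5) on the arm's face, reached either anti to the two axial methyls (arm equatorial) or on the arm's own side (arm axial), so H5 ends cis to C9 and trans to the C10 methyl (5R), and oxidation with retention gives the diol.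

Step 5
Reactants: 10 3-[(1S,2R)-2-(hydroxymethyl)-1,3,3-trimethylcyclohexyl]propan-1-ol
Product: 11 {(1R,2S)-2,6,6-trimethyl-2-[3-(triethylsilyloxy)propyl]cyclohexyl}methanol
Conditions: TESCl (1.05 equiv), imidazole, CH2Cl2, −20 °C
Reagents that add atoms: chlorotriethylsilane, CC[Si](Cl)(CC)CC
Why: Sterically selective silylation: C12–OH is an open primary alcohol, whereas C6–OH hangs on a carbon flanked by two quaternary centres and reacts far more slowly.

Step 6
Reactants: 11 {(1R,2S)-2,6,6-trimethyl-2-[3-(triethylsilyloxy)propyl]cyclohexyl}methanol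
Product: 12 (1R,2S)-2,6,6-trimethyl-2-[3-(triethylsilyloxy)propyl]cyclohexane-1-carbaldehyde
Conditions: Dess–Martin periodinane, pyridine, CH2Cl2, 0–23 °C
Reagents that add atoms: none
Why: Dess–Martin oxidation is fast and essentially neutral, spares the TES ether and gives no opportunity for enolisation at the hindered C5 centre.

Step 7
Reactants: 12 (1R,2S)-2,6,6-trimethyl-2-[3-(triethylsilyloxy)propyl]cyclohexane-1-carbaldehyde; 13 methyl (E)-3-iodoacrylate
Product: 14 methyl (2E,4R)-4-hydroxy-4-{(1R,2S)-2,6,6-trimethyl-2-[3-(triethylsilyloxy)propyl]cyclohexyl}but-2-enoate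
Conditions: CrCl2 (5 equiv), NiCl2 (1 mol %), 13 (2.5 equiv), DMSO–THF, 23 °C
Reagents that add atoms: methyl (E)-3-iodoacrylate (13), COC(=O)/C=C/I
Why: Nozaki–Hiyama–Kishi coupling forms C6–C7 with retention of the E geometry and tolerates ester and silyl ether; C6 is set only provisionally (with the formyl H lodged between C4 and C10 the vinyl group should enter past C10 so that the bulky chromium alkoxide turns to the smaller C4 side, giving 6R), the epimers are separable, and the final C6 configuration comes from step 16.

Step 8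
Reactants: 14 methyl (2E,4R)-4-hydroxy-4-{(1R,2S)-2,6,6-trimethyl-2-[3-(triethylsilyloxy)propyl]cyclohexyl}but-2-enoate
Product: 15 methyl (2E,4R)-4-(tert-butyldimethylsilyloxy)-4-{(1R,2S)-2,6,6-trimethyl-2-[3-(triethylsilyloxy)propyl]cyclohexyl}but-2-enoate
Conditions: TBSOTf, 2,6-lutidine, CH2Cl2, −78 → 0 °C
Reagents that add atoms: tert-butyldimethylsilyl triflate, CC(C)(C)[Si](C)(C)OS(=O)(=O)C(F)(F)F
Why: Silylation with the triflate and a hindered base is the usual way to cap a crowded secondary alcohol, and it blocks oxa-Michael addition of O6 to the later enal.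

Step 9
Reactants: 15 methyl (2E,4R)-4-(tert-butyldimethylsilyloxy)-4-{(1R,2S)-2,6,6-trimethyl-2-[3-(triethylsilyloxy)propyl]cyclohexyl}but-2-enoate
Product: 16 methyl (2E,4R)-4-(tert-butyldimethylsilyloxy)-4-[(1R,2S)-2-(3-hydroxypropyl)-2,6,6-trimethylcyclohexyl]but-2-enoate
Conditions: PPTS (cat.), MeOH–CH2Cl2, 0 °C
Reagents that add atoms: none
Why: Acid-catalysed methanolysis removes a primary TES ether far faster than a crowded secondary TBS ether, so only C12–OH is released.

Step 10
Reactants: 16 methyl (2E,4R)-4-(tert-butyldimethylsilyloxy)-4-[(1R,2S)-2-(3-hydroxypropyl)-2,6,6-trimethylcyclohexyl]but-2-enoate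
Product: 18 methyl (2E,4R)-4-(tert-butyldimethylsilyloxy)-4-{(1R,2S)-2,6,6-trimethyl-2-[(E)-3-oxoprop-1-enyl]cyclohexyl}but-2-enoate, via saturated C12 aldehyde 17 (not isolated)
Conditions: IBX (4 equiv), DMSO–fluorobenzene, 23 → 70 °C
Reagents that add atoms: none
Why: IBX oxidises the alcohol and then dehydrogenates the aldehyde through its enol (one-pot alcohol-to-enal oxidation); only C9–C11 can be desaturated, the E-enal is favoured, and silyl ether and enoate are inert.

Step 11
Reactants: 18 methyl (2E,4R)-4-(tert-butyldimethylsilyloxy)-4-{(1R,2S)-2,6,6-trimethyl-2-[(E)-3-oxoprop-1-enyl]cyclohexyl}but-2-enoate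
Product: 19 methyl (5R,6R,9S,10S)-6-(tert-butyldimethylsilyloxy)-12-oxo-13,14,15,16-tetranorlabd-7-en-17-oate
Conditions: PMe3 (0.3 equiv), tert-amyl alcohol, 0.02 M, 23 → 40 °C, argon
Reagents that add atoms: none
Why: PMe3 adds reversibly to C7 of the γ-silyloxy enoate, the resulting C8 ester enolate attacks C9 of the enal, and proton transfer from C8 (relayed by the alcohol) followed by E1cB loss of PMe3 restores C7=C8, so 18 is simply isomerised to 19; this is the intramolecular Rauhut–Currier (vinylogous Morita–Baylis–Hillman) reaction known for tethered enoate/enal and enoate/enone pairs under trialkylphosphine catalysis. Ring B closes in the 6-exo-trig mode with respect to the C9=C11 acceptor, with the enolate exocyclic. C9 is set in a chair-like transition state built on the ring-A chair that has both arms equatorial: the C11–C12 terminus points outwards (pseudo-equatorial), hence cis to the axial C10 methyl, giving 9S, whereas an axial terminus would run into H5 and the C7 substituents. The step needs cross-selectivity against the usual electronic bias, in which the catalyst would attack the more electrophilic enal: here C9 is neopentyl (next to quaternary C10) and closed to the phosphine, C7 carries only the secondary C6 carbon whose C–O bond also lowers the enoate LUMO, and the productive pairing (reactive ester enolate onto the better acceptor, giving the more stable aldehyde enolate) is downhill while the reverse pairing is not. The 6R configuration puts H6, not the silyloxy group, into the cleft between C4 and C10, so the ground-state rotamer about C5–C6 already holds C7 gauche to C10 with C8 near C9, and the silyl ether ends equatorial. High dilution suppresses intermolecular coupling, and the eight-membered Morita–Baylis–Hillman closure onto C12 cannot compete.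

Step 12
Reactants: 19 methyl (5R,6R,9S,10S)-6-(tert-butyldimethylsilyloxy)-12-oxo-13,14,15,16-tetranorlabd-7-en-17-oate; 20 2-(triphenylphosphoranylidene)propanal
Product: 21 methyl (5R,6R,9S,10S,12E)-6-(tert-butyldimethylsilyloxy)-14-oxo-15-norlabda-7,12-dien-17-oate
Conditions: 20 (1.5 equiv), toluene, 90 °C
Reagents that add atoms: 2-(triphenylphosphoranylidene)propanal (20), CC(C=O)=P(c1ccccc1)(c1ccccc1)c1ccccc1
Why: Wittig reaction of a stabilised α-methyl ylide with an unhindered aldehyde gives the trisubstituted C12=C13 bond with the E geometry (C11 trans to the formyl group) under neutral conditions that leave C9 and the ring enoate alone.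

Step 13
Reactants: 21 methyl (5R,6R,9S,10S,12E)-6-(tert-butyldimethylsilyloxy)-14-oxo-15-norlabda-7,12-dien-17-oate; 6 methyltriphenylphosphonium bromide
Product: 22 methyl (5R,6R,9S,10S,12E)-6-(tert-butyldimethylsilyloxy)labda-7,12,14-trien-17-oate
Conditions: 6 (1.5 equiv), KOtBu (1.4 equiv), THF, 0 °C; then 21, −78 → 0 °C
Reagents that add atoms: methyltriphenylphosphonium bromide (6), C[P+](c1ccccc1)(c1ccccc1)c1ccccc1.[Br-]
Why: Wittig methylenation: the unstabilised ylide attacks the aldehyde carbonyl far faster than the hindered ring enoate, and the C12=C13 geometry is not touched.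

Step 14
Reactants: 22 methyl (5R,6R,9S,10S,12E)-6-(tert-butyldimethylsilyloxy)labda-7,12,14-trien-17-oate
Product: 23 methyl (5R,6R,9S,10S,12E)-6-hydroxylabda-7,12,14-trien-17-oate
Conditions: TBAF, AcOH (1:1), THF, 23–45 °C
Reagents that add atoms: none
Why: Fluoride-induced desilylation, buffered with acetic acid so that neither the enoate is deconjugated by base nor the diene exposed to strong acid.

Step 15
Reactants: 23 methyl (5R,6R,9S,10S,12E)-6-hydroxylabda-7,12,14-trien-17-oate
Product: 24 methyl (5R,9S,10S,12E)-6-oxolabda-7,12,14-trien-17-oate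
Conditions: Dess–Martin periodinane, pyridine, CH2Cl2, 0 °C
Reagents that add atoms: none
Why: Dess–Martin oxidation of the allylic alcohol is neutral and spares the diene; C5, now α to the ketone, is already in the favoured trans-decalin arrangement, and 24 is reduced without storage.

Step 16
Reactants: 24 methyl (5R,9S,10S,12E)-6-oxolabda-7,12,14-trien-17-oate
Product: 25 methyl (5R,6S,9S,10S,12E)-6-hydroxylabda-7,12,14-trien-17-oate
Conditions: NaBH4, CeCl3·7H2O, MeOH, −78 → −40 °C
Reagents that add atoms: none
Why: Luche reduction (1,2-selective): on the rigid trans-decalin the axial methyls on C4 and C10 close one face of the C6 carbonyl, so hydride enters from the H5/H9 face and pushes the hydroxyl into the axial position on the methyl face, giving 6S.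

Step 17
Reactants: 25 methyl (5R,6S,9S,10S,12E)-6-hydroxylabda-7,12,14-trien-17-oate
Product: 26 (5R,6S,9S,10S,12E)-6-hydroxylabda-7,12,14-trien-17-oic acid
Conditions: LiOH, THF–MeOH–H2O, 50 °C; then cold dilute HCl to pH 4
Reagents that add atoms: lithium hydroxide, [Li+].[OH-]
Why: Saponification is done before acetylation so that no acetate is at risk; H6 is pseudo-equatorial and poorly aligned with the π system, which protects the γ-hydroxy enoate from base-induced isomerisation, and lactonisation is impossible because C6 and C17 are trans on C7=C8.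

Step 18
Reactants: 26 (5R,6S,9S,10S,12E)-6-hydroxylabda-7,12,14-trien-17-oic acid; 27 acetic anhydride
Product: 29 (5R,6S,9S,10S,12E)-6-acetoxylabda-7,12,14-trien-17-oic acid (target), via mixed acetic anhydride 28 (not isolated)
Conditions: 27 (5 equiv), pyridine, DMAP (0.2 equiv), CH2Cl2, 23–40 °C; then H2O–THF, 23 °C
Reagents that add atoms: acetic anhydride (27), CC(=O)OC(C)=O
Why: DMAP-catalysed acetylation overcomes the axial, hindered position of O6 with retention at C6; the carboxyl group is acylated as well, but the mixed anhydride is hydrolysed on adding water while the secondary acetate stays.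

Compound list
1 | 2,2,6-trimethylcyclohexan-1-one (racemic) | CC1CCCC(C)(C)C1=O | starting material
2 | allyl chloroformate | C=CCOC(=O)Cl | starting material
3 | lithium 2,6,6-trimethylcyclohex-1-en-1-olate | [Li+].[O-]C1=C(C)CCCC1(C)C | intermediate
4 | allyl 2,6,6-trimethylcyclohex-1-en-1-yl carbonate | C=CCOC(=O)OC1=C(C)CCCC1(C)C | intermediate
5 | (S)-2-allyl-2,6,6-trimethylcyclohexan-1-one | C=CC[C@]1(C)CCCC(C)(C)C1=O | intermediate
6 | methyltriphenylphosphonium bromide | C[P+](c1ccccc1)(c1ccccc1)c1ccccc1.[Br-] | starting material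
7 | (S)-1-allyl-1,3,3-trimethyl-2-methylidenecyclohexane | C=CC[C@]1(C)CCCC(C)(C)C1=C | intermediate
8 | thexyl[3-(1,3,3-trimethyl-2-methylidenecyclohexyl)propyl]borane, C10 arranged as in 7 | CC(C)C(C)(C)BCCC[C@]1(C)CCCC(C)(C)C1=C | intermediate
9 | B-thexylborepane trans-fused to ring A (boron bonded to C6 and C12, H5 cis to C9) | CC(C)C(C)(C)B1CCC[C@]2(C)CCCC(C)(C)[C@H]2C1 | intermediate
10 | 3-[(1S,2R)-2-(hydroxymethyl)-1,3,3-trimethylcyclohexyl]propan-1-ol | OCCC[C@]1(C)CCCC(C)(C)[C@H]1CO | intermediate
11 | {(1R,2S)-2,6,6-trimethyl-2-[3-(triethylsilyloxy)propyl]cyclohexyl}methanol | CC[Si](CC)(CC)OCCC[C@]1(C)CCCC(C)(C)[C@H]1CO | intermediate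
12 | (1R,2S)-2,6,6-trimethyl-2-[3-(triethylsilyloxy)propyl]cyclohexane-1-carbaldehyde | CC[Si](CC)(CC)OCCC[C@]1(C)CCCC(C)(C)[C@H]1C=O | intermediate
13 | methyl (E)-3-iodoacrylate | COC(=O)/C=C/I | starting material
14 | methyl (2E,4R)-4-hydroxy-4-{(1R,2S)-2,6,6-trimethyl-2-[3-(triethylsilyloxy)propyl]cyclohexyl}but-2-enoate | CC[Si](CC)(CC)OCCC[C@]1(C)CCCC(C)(C)[C@H]1[C@H](O)/C=C/C(=O)OC | intermediate
15 | methyl (2E,4R)-4-(tert-butyldimethylsilyloxy)-4-{(1R,2S)-2,6,6-trimethyl-2-[3-(triethylsilyloxy)propyl]cyclohexyl}but-2-enoate | CC[Si](CC)(CC)OCCC[C@]1(C)CCCC(C)(C)[C@H]1[C@H](O[Si](C)(C)C(C)(C)C)/C=C/C(=O)OC | intermediate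
16 | methyl (2E,4R)-4-(tert-butyldimethylsilyloxy)-4-[(1R,2S)-2-(3-hydroxypropyl)-2,6,6-trimethylcyclohexyl]but-2-enoate | OCCC[C@]1(C)CCCC(C)(C)[C@H]1[C@H](O[Si](C)(C)C(C)(C)C)/C=C/C(=O)OC | intermediate
17 | methyl (2E,4R)-4-(tert-butyldimethylsilyloxy)-4-[(1R,2S)-2,6,6-trimethyl-2-(3-oxopropyl)cyclohexyl]but-2-enoate | O=CCC[C@]1(C)CCCC(C)(C)[C@H]1[C@H](O[Si](C)(C)C(C)(C)C)/C=C/C(=O)OC | intermediate
18 | methyl (2E,4R)-4-(tert-butyldimethylsilyloxy)-4-{(1R,2S)-2,6,6-trimethyl-2-[(E)-3-oxoprop-1-enyl]cyclohexyl}but-2-enoate (ring-A bis-acceptor) | O=C/C=C/[C@]1(C)CCCC(C)(C)[C@H]1[C@H](O[Si](C)(C)C(C)(C)C)/C=C/C(=O)OC | intermediate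
19 | methyl (5R,6R,9S,10S)-6-(tert-butyldimethylsilyloxy)-12-oxo-13,14,15,16-tetranorlabd-7-en-17-oate (ring-B enoate with C9 acetaldehyde arm) | O=CC[C@@H]1C(C(=O)OC)=C[C@@H](O[Si](C)(C)C(C)(C)C)[C@@H]2C(C)(C)CCC[C@@]12C | intermediate
20 | 2-(triphenylphosphoranylidene)propanal | CC(C=O)=P(c1ccccc1)(c1ccccc1)c1ccccc1 | starting material
21 | methyl (5R,6R,9S,10S,12E)-6-(tert-butyldimethylsilyloxy)-14-oxo-15-norlabda-7,12-dien-17-oate | O=C/C(C)=C/C[C@@H]1C(C(=O)OC)=C[C@@H](O[Si](C)(C)C(C)(C)C)[C@@H]2C(C)(C)CCC[C@@]12C | intermediate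
22 | methyl (5R,6R,9S,10S,12E)-6-(tert-butyldimethylsilyloxy)labda-7,12,14-trien-17-oate | C=C/C(C)=C/C[C@@H]1C(C(=O)OC)=C[C@@H](O[Si](C)(C)C(C)(C)C)[C@@H]2C(C)(C)CCC[C@@]12C | intermediate
23 | methyl (5R,6R,9S,10S,12E)-6-hydroxylabda-7,12,14-trien-17-oate | C=C/C(C)=C/C[C@@H]1C(C(=O)OC)=C[C@@H](O)[C@@H]2C(C)(C)CCC[C@@]12C | intermediate
24 | methyl (5R,9S,10S,12E)-6-oxolabda-7,12,14-trien-17-oate | C=C/C(C)=C/C[C@@H]1C(C(=O)OC)=CC(=O)[C@@H]2C(C)(C)CCC[C@@]12C | intermediate
25 | methyl (5R,6S,9S,10S,12E)-6-hydroxylabda-7,12,14-trien-17-oate | C=C/C(C)=C/C[C@@H]1C(C(=O)OC)=C[C@H](O)[C@@H]2C(C)(C)CCC[C@@]12C | intermediate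
26 | (5R,6S,9S,10S,12E)-6-hydroxylabda-7,12,14-trien-17-oic acid | C=C/C(C)=C/C[C@@H]1C(C(=O)O)=C[C@H](O)[C@@H]2C(C)(C)CCC[C@@]12C | intermediate
27 | acetic anhydride | CC(=O)OC(C)=O | starting material
28 | acetic (5R,6S,9S,10S,12E)-6-acetoxylabda-7,12,14-trien-17-oic anhydride | C=C/C(C)=C/C[C@@H]1C(C(=O)OC(C)=O)=C[C@H](OC(C)=O)[C@@H]2C(C)(C)CCC[C@@]12C | intermediate
29 | (5R,6S,9S,10S,12E)-6-acetoxylabda-7,12,14-trien-17-oic acid | C=C/C(C)=C/C[C@@H]1C(C(=O)O)=C[C@H](OC(C)=O)[C@@H]2C(C)(C)CCC[C@@]12C | target

Total step count: 18. Longest linear sequence: 18 steps (from 1).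

Steps most likely to fail

Step 11. Three processes could defeat the ring closure:
- The phosphine may not engage the crowded C7, so there is no turnover.
- The phosphine may be consumed through a proton shift and loss of silyloxide.
- Base-type isomerisation of the γ-silyloxy enoate may outrun the ring closure.

The fallback gives up catalysis and separates the C–C bond formation from the regeneration of the alkene. It sets out from 18. Lithium thiophenolate (1.1 equiv, THF, −78 to −20 °C, then NH4Cl) triggers a stoichiometric sulfa-Michael/Michael sequence. Every unproductive thiolate adduct can revert in this sequence, and only the cyclised aldehyde enolate is carried forward. It should give the 7-phenylsulfanyl-7,8-dihydro adduct F1. One equivalent of mCPBA (CH2Cl2, −78 °C) should give the sulfoxide F2. Warming F2 in toluene over CaCO3 brings about syn-elimination towards the acidic H8, which is cis to sulfur. The route is rejoined at 19.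

Step 4. Two vinyl groups may end up on one boron faster than the hindered C5=C6 bond is reached within the molecule. The exocyclic alkene would then be hydroborated from outside, with loss of facial control at C5. The fallback replaces kinetic tether control by thermodynamic control at an epimerisable centre. It sets out from 7.
- 9-BBN (THF, then NaBO3) attacks only the vinyl group and should give the alkenol F3.
- TESCl and imidazole convert F3 into the silyl ether F4.
- BH3·SMe2 followed by NaBO3 hydroborates the exocyclic alkene without facial control. This gives 11 together with the C5-epimeric alcohol F5.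
- Dess–Martin oxidation of the mixture gives 12 and the C5-epimeric aldehyde F6.

C5 is now α to a carbonyl, so DBU in toluene interconverts the two aldehydes. The isomer with an axial CH3 rather than an axial CH2R next to the axial C4 methyl should be somewhat favoured. Aldehyde 12 is separated by chromatography and F6 is returned to the equilibration. The route is rejoined at 12.

Step 7. Addition of the bulky, mild vinylchromium reagent to an aldehyde flanked by two quaternary carbons may be slower than self-coupling and decay of the reagent. The fallback uses a slim, strongly nucleophilic acetylide and sets the alkene geometry in a separate step. It sets out from 12. Methyl propiolate is deprotonated with LiHMDS (THF, −78 °C) and should add to the aldehyde to give the propargylic alcohol F7. Alkoxide-directed trans-hydroalumination with Red-Al (THF, −72 °C, then a proton quench) converts the ynoate into the E-enoate. The route is rejoined at 14.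

Further compounds
F1 | step 11 | methyl (5R,6S,9R,10S)-6-(tert-butyldimethylsilyloxy)-12-oxo-7-(phenylsulfanyl)-13,14,15,16-tetranorlabdan-17-oate (7-SPh and 8-CO2Me equatorial) | O=CC[C@@H]1[C@@H](C(=O)OC)[C@H](Sc3ccccc3)[C@@H](O[Si](C)(C)C(C)(C)C)[C@@H]2C(C)(C)CCC[C@@]12C
F2 | step 11 | sulfoxide of F1 (7-phenylsulfinyl, mixture at sulfur) | O=CC[C@@H]1[C@@H](C(=O)OC)[C@H](S(=O)c3ccccc3)[C@@H](O[Si](C)(C)C(C)(C)C)[C@@H]2C(C)(C)CCC[C@@]12C
F3 | step 4 | 3-[(1S)-1,3,3-trimethyl-2-methylidenecyclohexyl]propan-1-ol | OCCC[C@]1(C)CCCC(C)(C)C1=C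
F4 | step 4 | triethyl{3-[(1S)-1,3,3-trimethyl-2-methylidenecyclohexyl]propoxy}silane | CC[Si](CC)(CC)OCCC[C@]1(C)CCCC(C)(C)C1=C
F5 | step 4 | {(1S,2S)-2,6,6-trimethyl-2-[3-(triethylsilyloxy)propyl]cyclohexyl}methanol (C5 epimer of 11) | CC[Si](CC)(CC)OCCC[C@]1(C)CCCC(C)(C)[C@@H]1CO
F6 | step 4 | (1S,2S)-2,6,6-trimethyl-2-[3-(triethylsilyloxy)propyl]cyclohexane-1-carbaldehyde (C5 epimer of 12) | CC[Si](CC)(CC)OCCC[C@]1(C)CCCC(C)(C)[C@@H]1C=O
F7 | step 7 | methyl (4S)-4-hydroxy-4-{(1R,2S)-2,6,6-trimethyl-2-[3-(triethylsilyloxy)propyl]cyclohexyl}but-2-ynoate (C6 arranged in space as in 14) | CC[Si](CC)(CC)OCCC[C@]1(C)CCCC(C)(C)[C@H]1[C@H](O)C#CC(=O)OC
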